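## Retrosynthetic overview

1. Feature: ring A is a benzene ring whose only substituent is the C7 oxygen, and it joins the rest of the molecule only through the C4a–C8a edge of ring C. The single stereocentre C2 belongs to ring C alone, so ring A can be grown last on a monocyclic 2-aryl-2,3-dihydropyran-4-one that already holds (S)-C2.
2. Last bond: C3'–CH= of the (E)-3-hydroxy-3-methylbut-1-enyl chain, made by Mizoroki–Heck reaction of the C3' aryl bromide with 2-methylbut-3-en-2-ol.
3. Key disconnection: C4a–C5 and C8–C8a, a [4+2] cycloaddition of Rawal's diene to the sulfinyl-activated C4a=C8a bond (pyranone C5=C6), followed by loss of Me2NH and PhSOH.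
4. The sulfinyl pyranone comes from the parent (2S)-pyranone by C5 iodination, C–S coupling and S-oxidation. That pyranone comes from the ring B aldehyde and Danishefsky's diene by an enantioselective hetero-Diels–Alder reaction that forms ring C and sets C2.
5. The aldehyde comes from 3-bromo-4-hydroxybenzaldehyde by O-allylation, Claisen rearrangement, O-methylation and cross-metathesis. Order of rings: B (bought), C, A.

Key step: step 9

Assumption: the BINOL–titanium catalyst is taken to shield the same aldehyde face as in its allylation and Mukaiyama aldol reactions of benzaldehydes, so that (S)-BINOL gives the (2S)-pyranone. If the first sample proves to be (2R), (R)-BINOL is used instead and nothing else changes.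

## Route

Step 1
Reactants: 1 3-bromo-4-hydroxybenzaldehyde; 2 allyl bromide
Product: 3 3-bromo-4-(prop-2-en-1-yloxy)benzaldehyde
Conditions: K2CO3, DMF, rt
Reagents that add atoms: none
Why: Williamson ether synthesis, in which the phenoxide of 1 displaces bromide from the allylic halide by SN2 while the aldehyde and the aryl bromide are inert to K2CO3.

Step 2
Reactants: 3 3-bromo-4-(prop-2-en-1-yloxy)benzaldehyde
Product: 4 3-bromo-4-hydroxy-5-(prop-2-en-1-yl)benzaldehyde
Conditions: PhNEt2, 200 °C
Reagents that add atoms: none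
Why: Aromatic Claisen rearrangement, whose [3,3]-shift can end productively only at C5, the one free ortho position, after which tautomerisation restores the phenol.

Step 3
Reactants: 4 3-bromo-4-hydroxy-5-(prop-2-en-1-yl)benzaldehyde
Product: 5 3-bromo-4-methoxy-5-(prop-2-en-1-yl)benzaldehyde
Conditions: MeI, K2CO3, DMF, rt
Reagents that add atoms: iodomethane, CI
Why: Williamson O-methylation of an acidic phenol, placed before the metathesis so that no free phenol ever sits next to the prenyl group when acid is used later.

Step 4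
Reactants: 5 3-bromo-4-methoxy-5-(prop-2-en-1-yl)benzaldehyde
Product: 6 3-bromo-4-methoxy-5-(3-methylbut-2-en-1-yl)benzaldehyde
Conditions: 2-methylbut-2-ene (excess), second-generation Grubbs catalyst (H2IMes)(PCy3)Cl2Ru=CHPh (3 mol %), CH2Cl2, 40 °C, sealed tube
Reagents that add atoms: 2-methylbut-2-ene, CC=C(C)C
Why: Olefin cross-metathesis of a terminal alkene with excess 2-methylbut-2-ene is the standard conversion of allyl into prenyl, and it tolerates the aldehyde, aryl bromide and ether.

Step 5
Reactants: 6 3-bromo-4-methoxy-5-(3-methylbut-2-en-1-yl)benzaldehyde; 7 Danishefsky's diene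
Product: 9 (2S)-2-[3-bromo-4-methoxy-5-(3-methylbut-2-en-1-yl)phenyl]-2,3-dihydro-4H-pyran-4-one, via silylated Mukaiyama aldol adduct 8 (not isolated)
Conditions: (S)-BINOL (20 mol %), Ti(OiPr)4 (10 mol %), 4 Å MS, Et2O, −20 °C; then TFA, CH2Cl2, 0 °C
Reagents that add atoms: none
Why: BINOL–titanium-catalysed hetero-Diels–Alder reaction running through a Mukaiyama aldol addition, in which the chiral titanium complex binds the aldehyde and shields one face so that the diene terminus sets C2 as (S), and brief TFA treatment closes ring C by 6-endo attack of the oxygen on the methoxy enone with loss of methanol.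

Step 6
Reactants: 9 (2S)-2-[3-bromo-4-methoxy-5-(3-methylbut-2-en-1-yl)phenyl]-2,3-dihydro-4H-pyran-4-one
Product: 10 (2S)-2-[3-bromo-4-methoxy-5-(3-methylbut-2-en-1-yl)phenyl]-5-iodo-2,3-dihydro-4H-pyran-4-one
Conditions: I2, pyridine–CH2Cl2, 0 °C → rt, dark
Reagents that add atoms: iodine, II
Why: Pyridine-promoted alpha-iodination of an enone at C5, the only nucleophilic carbon of the vinylogous ester, chosen because iodine adds to the prenyl alkene only reversibly whereas a sulfenyl halide or an acid-activated N-thioimide would add to it irreversibly.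

Step 7
Reactants: 10 (2S)-2-[3-bromo-4-methoxy-5-(3-methylbut-2-en-1-yl)phenyl]-5-iodo-2,3-dihydro-4H-pyran-4-one
Product: 11 (2S)-2-[3-bromo-4-methoxy-5-(3-methylbut-2-en-1-yl)phenyl]-5-(phenylsulfanyl)-2,3-dihydro-4H-pyran-4-one
Conditions: Bu3SnSPh (1.1 equiv), Pd(PPh3)4 (5 mol %), PhMe, 65 °C
Reagents that add atoms: tributyl(phenylsulfanyl)stannane, CCCC[Sn](CCCC)(CCCC)Sc1ccccc1
Why: Palladium-catalysed C–S cross-coupling with a tin thiolate (Migita type, Stille-like transmetalation), in which zerovalent palladium inserts into the activated vinylic carbon–iodine bond well before the electron-rich, ortho-substituted aryl carbon–bromine bond, and the base-free medium keeps free thiolate away from C6 and leaves C2 untouched.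

Step 8
Reactants: 11 (2S)-2-[3-bromo-4-methoxy-5-(3-methylbut-2-en-1-yl)phenyl]-5-(phenylsulfanyl)-2,3-dihydro-4H-pyran-4-one
Product: 12 (2S)-2-[3-bromo-4-methoxy-5-(3-methylbut-2-en-1-yl)phenyl]-5-(phenylsulfinyl)-2,3-dihydro-4H-pyran-4-one (both epimers at sulfur)
Conditions: mCPBA (1.0 equiv), CH2Cl2, −78 → −20 °C
Reagents that add atoms: 3-chloroperoxybenzoic acid, O=C(OO)c1cccc(Cl)c1
Why: Chemoselective sulfide-to-sulfoxide oxidation, in which sulfur is oxidised much faster than the trisubstituted alkene is epoxidised at low temperature, the aprotic medium spares the electrophilic C6, and both sulfur epimers are used together because sulfur leaves in step 9.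

Step 9
Reactants: 12 (2S)-2-[3-bromo-4-methoxy-5-(3-methylbut-2-en-1-yl)phenyl]-5-(phenylsulfinyl)-2,3-dihydro-4H-pyran-4-one (both epimers at sulfur); 13 Rawal's diene
Product: 16 (2S)-2-[3-bromo-4-methoxy-5-(3-methylbut-2-en-1-yl)phenyl]-7-hydroxy-2,3-dihydro-4H-chromen-4-one, via cis-fused cycloadduct 14 (not isolated), via angular sulfinyl enone 15 (not isolated)
Conditions: 13 (1.5 equiv), PhMe, 0 °C → rt; aq HF, MeCN, 0 °C; aq NaHCO3 wash; PhMe, 70 °C
Reagents that add atoms: none
Why: Proposed new method: the CH2 terminus of 13, the carbon that receives the push of both the amino and the siloxy group, should bond to C8a (pyranone C6), the beta carbon of the C4 ketone and of the sulfinyl group, while the aminated terminus bonds to C4a (pyranone C5); ring A thus closes by an intermolecular, asynchronous [4+2] cycloaddition (four diene carbons plus C4a–C8a) and the oxygenated carbon lands at C7, not C6, which is the one selectivity the step needs and which the matched polarisation of the two partners secures. The closest known reactions are the cycloadditions of sulfinylquinones and of chromones bearing an acceptor at C3 with 1,3-dioxygenated dienes, followed by sulfoxide loss and aromatisation; a monocyclic 5-sulfinyl-2,3-dihydropyran-4-one has not been used as the two-carbon partner. In the ketone-endo adduct 14 both H8a and H5 stand syn to sulfur, and elimination towards C5 would give an enaminone able to push O1 out of C8a, so the amine is removed first: HF cleaves the silyl enol ether and the protonated amine leaves C5 by beta-elimination through the enol of the C7 ketone to give 15, where C5 is sp2 and H8a is the only hydrogen left for the sulfoxide. Gentle heating then takes PhSOH out by thermal syn-elimination across C4a–C8a, and enolisation of the C7 carbonyl completes the benzene ring of 16. The three transient sp3 centres C4a, C5 and C8a are all erased, so facial selectivity, endo/exo selectivity and the sulfur configuration are without consequence. C2 is carried through because C2–O1 stays an unactivated ether bond until the last event and because dimethylamine is washed out as its salt before the base-sensitive flavanone exists; toluene is used to disfavour a free zwitterion that could eject O1.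

Step 10
Reactants: 16 (2S)-2-[3-bromo-4-methoxy-5-(3-methylbut-2-en-1-yl)phenyl]-7-hydroxy-2,3-dihydro-4H-chromen-4-one; 17 2-methylbut-3-en-2-ol
Product: 18 (2S)-7-hydroxy-2-{3-[(1E)-3-hydroxy-3-methylbut-1-en-1-yl]-4-methoxy-5-(3-methylbut-2-en-1-yl)phenyl}-2,3-dihydro-4H-chromen-4-one
Conditions: 17 (3 equiv), Pd(P(t-Bu)3)2 (5 mol %), Cy2NMe (2.5 equiv), dioxane, 45 °C
Reagents that add atoms: none
Why: Mizoroki–Heck reaction, in which the arylpalladium adds to the unsubstituted alkene terminus and can lose only a benzylic hydrogen (the carbinol carbon has none), giving the (E)-styrenyl alcohol, while the hindered amine, the low temperature and the C7 phenoxide formed in the medium (which lowers the acidity at C3) should hold back retro-oxa-Michael opening at C2–O1.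

## Compound list

| No. | Name | SMILES | Role |
|---|---|---|---|
| 1 | 3-bromo-4-hydroxybenzaldehyde | O=Cc1ccc(O)c(Br)c1 | starting material |
| 2 | allyl bromide | C=CCBr | starting material |
| 3 | 3-bromo-4-(prop-2-en-1-yloxy)benzaldehyde | C=CCOc1ccc(C=O)cc1Br | intermediate |
| 4 | 3-bromo-4-hydroxy-5-(prop-2-en-1-yl)benzaldehyde | C=CCc1cc(C=O)cc(Br)c1O | intermediate |
| 5 | 3-bromo-4-methoxy-5-(prop-2-en-1-yl)benzaldehyde | C=CCc1cc(C=O)cc(Br)c1OC | intermediate |
| 6 | 3-bromo-4-methoxy-5-(3-methylbut-2-en-1-yl)benzaldehyde | COc1c(Br)cc(C=O)cc1CC=C(C)C | intermediate |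
| 7 | Danishefsky's diene, (E)-1-methoxy-3-(trimethylsilyloxy)buta-1,3-diene | CO/C=C/C(=C)O[Si](C)(C)C | starting material |
| 8 | (1E,5S)-5-[3-bromo-4-methoxy-5-(3-methylbut-2-en-1-yl)phenyl]-1-methoxy-5-(trimethylsilyloxy)pent-1-en-3-one | COc1c(Br)cc([C@H](CC(=O)/C=C/OC)O[Si](C)(C)C)cc1CC=C(C)C | intermediate |
| 9 | (2S)-2-[3-bromo-4-methoxy-5-(3-methylbut-2-en-1-yl)phenyl]-2,3-dihydro-4H-pyran-4-one | COc1c(Br)cc([C@@H]2CC(=O)C=CO2)cc1CC=C(C)C | intermediate |
| 10 | (2S)-2-[3-bromo-4-methoxy-5-(3-methylbut-2-en-1-yl)phenyl]-5-iodo-2,3-dihydro-4H-pyran-4-one | COc1c(Br)cc([C@@H]2CC(=O)C(I)=CO2)cc1CC=C(C)C | intermediate |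
| 11 | (2S)-2-[3-bromo-4-methoxy-5-(3-methylbut-2-en-1-yl)phenyl]-5-(phenylsulfanyl)-2,3-dihydro-4H-pyran-4-one | COc1c(Br)cc([C@@H]2CC(=O)C(Sc3ccccc3)=CO2)cc1CC=C(C)C | intermediate |
| 12 | (2S)-2-[3-bromo-4-methoxy-5-(3-methylbut-2-en-1-yl)phenyl]-5-(phenylsulfinyl)-2,3-dihydro-4H-pyran-4-one; sulfur left undefined, both epimers | COc1c(Br)cc([C@@H]2CC(=O)C(S(=O)c3ccccc3)=CO2)cc1CC=C(C)C | intermediate |
| 13 | Rawal's diene, (E)-1-(dimethylamino)-3-(tert-butyldimethylsilyloxy)buta-1,3-diene | CN(C)/C=C/C(=C)O[Si](C)(C)C(C)(C)C | starting material |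
| 14 | (2S)-2-[3-bromo-4-methoxy-5-(3-methylbut-2-en-1-yl)phenyl]-7-(tert-butyldimethylsilyloxy)-5-(dimethylamino)-4a-(phenylsulfinyl)-2,3,4a,5,8,8a-hexahydro-4H-chromen-4-one; cis ring fusion; C4a, C5, C8a and sulfur left undefined because all are lost | COc1c(Br)cc([C@@H]2CC(=O)C3(S(=O)c4ccccc4)C(N(C)C)C=C(O[Si](C)(C)C(C)(C)C)CC3O2)cc1CC=C(C)C | intermediate |
| 15 | (2S)-2-[3-bromo-4-methoxy-5-(3-methylbut-2-en-1-yl)phenyl]-4a-(phenylsulfinyl)-2,3,8,8a-tetrahydro-4H-chromene-4,7(4aH)-dione; cis ring fusion; C4a, C8a and sulfur left undefined | COc1c(Br)cc([C@@H]2CC(=O)C3(S(=O)c4ccccc4)C=CC(=O)CC3O2)cc1CC=C(C)C | intermediate |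
| 16 | (2S)-2-[3-bromo-4-methoxy-5-(3-methylbut-2-en-1-yl)phenyl]-7-hydroxy-2,3-dihydro-4H-chromen-4-one | COc1c(Br)cc([C@@H]2CC(=O)c3ccc(O)cc3O2)cc1CC=C(C)C | intermediate |
| 17 | 2-methylbut-3-en-2-ol | C=CC(C)(C)O | starting material |
| 18 | (2S)-7-hydroxy-2-{3-[(1E)-3-hydroxy-3-methylbut-1-en-1-yl]-4-methoxy-5-(3-methylbut-2-en-1-yl)phenyl}-2,3-dihydro-4H-chromen-4-one | COc1c(/C=C/C(C)(C)O)cc([C@@H]2CC(=O)c3ccc(O)cc3O2)cc1CC=C(C)C | target |

## Step count

Total step count: 10. Longest linear sequence: 10 steps (1 → 18).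

## Steps most likely to fail

**1. Step 9.**
- The diene may add to C8a stepwise, and the stabilised carbanion at C4a may then eject O1 and open ring C faster than it closes on the iminium carbon.
- The cycloaddition may need heat, so that sulfenic acid is lost towards C5 before the amine has been removed.
- The allylic sulfoxide of 15 may drift by [2,3]-sigmatropic shift.
- The sulfenic acid released may sulfenylate the new phenol ring.

The fallback uses known chemistry. It sets out from 6 and comes back at 16, and ring A is bought instead of built.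
- Methyl 2,4-dihydroxybenzoate is silylated at the non-chelated 4-OH (TBSCl, imidazole, CH2Cl2) to methyl 4-(tert-butyldimethylsilyloxy)-2-hydroxybenzoate F1.
- A crossed Claisen condensation with excess lithium enolate of tert-butyl acetate (LDA, THF, −78 → 0 °C) gives tert-butyl 3-[4-(tert-butyldimethylsilyloxy)-2-hydroxyphenyl]-3-oxopropanoate F2.
- Knoevenagel condensation of F2 with 6 (piperidine, AcOH, 4 Å MS, toluene) gives tert-butyl 3-[3-bromo-4-methoxy-5-(3-methylbut-2-en-1-yl)phenyl]-2-[4-(tert-butyldimethylsilyloxy)-2-hydroxybenzoyl]prop-2-enoate F3.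
- A cinchona-alkaloid thiourea catalyst closes ring C by enantioselective intramolecular oxa-Michael addition (toluene, −25 °C). The pseudoenantiomer that leads to the 2S series is used. The product is tert-butyl (2S)-2-[3-bromo-4-methoxy-5-(3-methylbut-2-en-1-yl)phenyl]-7-(tert-butyldimethylsilyloxy)-4-oxochromane-3-carboxylate F4.
- TsOH in warm toluene removes the tert-butyl ester with decarboxylation to give (2S)-2-[3-bromo-4-methoxy-5-(3-methylbut-2-en-1-yl)phenyl]-7-(tert-butyldimethylsilyloxy)-2,3-dihydro-4H-chromen-4-one F5.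
- TBAF–AcOH in THF at 0 °C then gives 16.

**2. Step 7.**
- The catalyst may be deactivated by thiolate.
- The vinylic iodide may be reduced.
- Insertion into the aryl carbon–bromine bond may begin if the temperature has to be raised.

The fallback is metal-free. It sets out from 9, skips 10 and comes back at 11.
- Compound 9 is opened with dimethylamine (2 M in THF, rt) by addition–elimination at C6. This cleaves C6–O1 and leaves C2–O1 intact, giving (1E,5S)-5-[3-bromo-4-methoxy-5-(3-methylbut-2-en-1-yl)phenyl]-1-(dimethylamino)-5-hydroxypent-1-en-3-one F6.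
- This enaminone is a far stronger carbon nucleophile than the vinylogous ester. It is sulfenylated at its alpha carbon by N-(phenylthio)succinimide in CH2Cl2 at 0 °C without an acid activator, conditions under which the prenyl alkene does not react. The product is (5S)-5-[3-bromo-4-methoxy-5-(3-methylbut-2-en-1-yl)phenyl]-1-(dimethylamino)-5-hydroxy-2-(phenylsulfanyl)pent-1-en-3-one F7.
- TFA in CH2Cl2 at 0 °C closes ring C again with loss of dimethylamine and gives 11.

**3. Step 10.**
- Slow oxidative addition into the electron-rich, ortho-substituted bromide may force a higher temperature.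
- At that temperature, amine-induced enolisation at C3 and retro-oxa-Michael cleavage of C2–O1 would erode the configuration.
- The tertiary allylic alcohol may ionise during work-up.

The fallback sets out from 16 and comes back at 18. It replaces the base-mediated alkene arylation by a base-free coupling with a preformed vinyl metal.
- 2-Methylbut-3-yn-2-ol is hydrostannylated (Bu3SnH, PdCl2(PPh3)2 cat., THF, 0 °C → rt) to (E)-2-methyl-4-(tributylstannyl)but-3-en-2-ol F8.
- A Migita–Kosugi–Stille coupling of 16 with F8 (Pd(PPh3)4, toluene, 90 °C, no base) gives 18 with the alkene geometry already fixed in the stannane.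

## Further compounds

F1 | step 9 | methyl 4-(tert-butyldimethylsilyloxy)-2-hydroxybenzoate | COC(=O)c1ccc(O[Si](C)(C)C(C)(C)C)cc1O
F2 | step 9 | tert-butyl 3-[4-(tert-butyldimethylsilyloxy)-2-hydroxyphenyl]-3-oxopropanoate | CC(C)(C)OC(=O)CC(=O)c1ccc(O[Si](C)(C)C(C)(C)C)cc1O
F3 | step 9 | tert-butyl 3-[3-bromo-4-methoxy-5-(3-methylbut-2-en-1-yl)phenyl]-2-[4-(tert-butyldimethylsilyloxy)-2-hydroxybenzoyl]prop-2-enoate (alkene geometry as formed) | COc1c(Br)cc(C=C(C(=O)OC(C)(C)C)C(=O)c2ccc(O[Si](C)(C)C(C)(C)C)cc2O)cc1CC=C(C)C
F4 | step 9 | tert-butyl (2S)-2-[3-bromo-4-methoxy-5-(3-methylbut-2-en-1-yl)phenyl]-7-(tert-butyldimethylsilyloxy)-4-oxochromane-3-carboxylate (C3 labile, left undefined) | COc1c(Br)cc([C@@H]2C(C(=O)OC(C)(C)C)C(=O)c3ccc(O[Si](C)(C)C(C)(C)C)cc3O2)cc1CC=C(C)C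
F5 | step 9 | (2S)-2-[3-bromo-4-methoxy-5-(3-methylbut-2-en-1-yl)phenyl]-7-(tert-butyldimethylsilyloxy)-2,3-dihydro-4H-chromen-4-one | COc1c(Br)cc([C@@H]2CC(=O)c3ccc(O[Si](C)(C)C(C)(C)C)cc3O2)cc1CC=C(C)C
F6 | step 7 | (1E,5S)-5-[3-bromo-4-methoxy-5-(3-methylbut-2-en-1-yl)phenyl]-1-(dimethylamino)-5-hydroxypent-1-en-3-one | COc1c(Br)cc([C@@H](O)CC(=O)/C=C/N(C)C)cc1CC=C(C)C
F7 | step 7 | (5S)-5-[3-bromo-4-methoxy-5-(3-methylbut-2-en-1-yl)phenyl]-1-(dimethylamino)-5-hydroxy-2-(phenylsulfanyl)pent-1-en-3-one (alkene geometry immaterial) | COc1c(Br)cc([C@@H](O)CC(=O)C(Sc2ccccc2)=CN(C)C)cc1CC=C(C)C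
F8 | step 10 | (E)-2-methyl-4-(tributylstannyl)but-3-en-2-ol | CC(C)(O)/C=C/[Sn](CCCC)(CCCC)CCCC
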